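**Retrosynthetic overview**
- Last event: mild hydrolysis of a C1 dimethyl ketal. Before it, the side chain is cut between the vinylic carbon C9' and the allylic carbon C10'. This gives a ring-bearing terminal alkyne (C8'≡C9'–H) and 1-octene.
- Enabling feature: C8'=C9' is an unbranched cis CH=CH, C9' carries only H and the n-octyl tail, and the seven methylenes C1'–C7' insulate it from the cyclohexene ring. C9' therefore maps onto an acidic alkyne C–H and C10' onto the CH2= end of 1-octene. Both carbons can be bound to one boron atom (temporary tether; alkyne as higher oxidation level) and joined by a boron-to-carbon 1,2-shift that also fixes the Z geometry.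
- Ring functions: C2=C3 comes from a regiodefined C1=C2 methyl enol ether (methoxyselenenylation, selenoxide elimination). C1'–C2' comes from copper-catalysed opening of a spiro-oxirane formed by Payne rearrangement, whose inversion at C5 makes the C4/C5 diol trans.
- Absolute configuration: Sharpless epoxidation of the C4=C5 allylic alcohol in the Birch diene of 3-methoxybenzyl alcohol.
- Rings: the six-membered carbocycle is inherited from the arene and is never closed. Transient rings appear in the order fused oxirane, spiro-oxirane, 9-BBN bicycle (boron carrier), and all are removed.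

Key step: step 6

Remark: locants C1–C6 (C1 = carbonyl carbon) and C1'–C17' (side chain, counted from the ring) are those of the target and are used for all intermediates.

Step 1
Reactants: 1 trimethylsilylacetylene; 2 1,6-dibromohexane
Product: 4 (8-bromooct-1-yn-1-yl)trimethylsilane, via lithium (trimethylsilyl)acetylide 3 (not isolated)
Conditions: n-BuLi (1.0 equiv), THF, −78 °C; then 2 (3 equiv), DMPU, −78 °C → rt
Reagents that add atoms: none
Why: SN2 alkylation of a lithium acetylide by a primary bromide, in which the excess of the symmetrical dibromide suppresses double substitution and the silyl group blocks the second acetylenic position.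

Step 2
Reactants: 5 3-methoxybenzyl alcohol
Product: 6 (5-methoxycyclohexa-1,4-dien-1-yl)methanol
Conditions: Li, NH3(l), THF, t-BuOH, −78 → −33 °C; solid NH4Cl
Reagents that add atoms: none
Why: Birch reduction keeps both donor-substituted carbons sp2, so the 1,4-diene carries a regiodefined enol ether at C1=C2 and an allylic-alcohol olefin at C4=C5, and the alkoxide form of the benzylic oxygen disfavours C–O hydrogenolysis.

Step 3
Reactants: 6 (5-methoxycyclohexa-1,4-dien-1-yl)methanol
Product: 7 [(1S,6S)-3-methoxy-7-oxabicyclo[4.1.0]hept-3-en-1-yl]methanol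
Conditions: Ti(OiPr)4 (10 mol %), L-(+)-diisopropyl tartrate (12 mol %), TBHP (decane), 4 Å MS, CH2Cl2, −25 °C; basic work-up
Reagents that add atoms: tert-butyl hydroperoxide CC(C)(C)OO
Why: Sharpless asymmetric epoxidation oxidises only the olefin of the titanium-bound allylic alkoxide (C4=C5) and leaves the enol ether alone, and L-(+)-tartrate delivers oxygen to the face from which C4, C1' and C6 run counterclockwise around C5, which sets C4 as (S) in its final form and C5 as the oxirane carbon that step 4 inverts.

Step 4
Reactants: 7 [(1S,6S)-3-methoxy-7-oxabicyclo[4.1.0]hept-3-en-1-yl]methanol; 4 (8-bromooct-1-yn-1-yl)trimethylsilane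
Product: 11 (1S,2S)-5-methoxy-1-(non-8-yn-1-yl)cyclohex-4-ene-1,2-diol, via Grignard reagent 8 (not isolated), via spiro-oxirane lithium alkoxide 9 (not isolated), via C-silylated diol 10 (not isolated)
Conditions: 4, Mg, THF (→ 8); 7, n-BuLi (1.0 equiv), LiCl, THF, −78 → 0 °C; 8 (2.5 equiv), CuI (15 mol %), −30 → 0 °C; aq NH4Cl; then K2CO3 (20 mol %), MeOH, rt
Reagents that add atoms: none
Why: Payne rearrangement with organocopper trapping, in which the C1' alkoxide attacks C5 opposite the oxirane C5–O bond (inversion at C5, C4–O untouched, hence the trans-diol with (4S,5S) configuration), the monovalent-copper-catalysed Grignard reagent opens only the unhindered CH2 terminus of the spiro-oxirane to forge C1'–C2', and catalytic carbonate in MeOH finally cleaves the alkynyl C–Si bond.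

Step 5
Reactants: 11 (1S,2S)-5-methoxy-1-(non-8-yn-1-yl)cyclohex-4-ene-1,2-diol
Product: 13 (1S,2S)-5,5-dimethoxy-1-(non-8-yn-1-yl)cyclohex-3-ene-1,2-diol, via 2-phenylselanyl dimethyl ketal 12 (not isolated)
Conditions: PhSeCl, 2,6-lutidine, MeOH–CH2Cl2, −78 °C; then 30% H2O2, pyridine, 0 °C → rt
Reagents that add atoms: methanol CO
Why: Alkoxyselenenylation of an enol ether followed by selenoxide syn-elimination, in which PhSe+ adds to the nucleophilic C2, MeOH traps the C1 oxocarbenium ion as the dimethyl ketal, and the selenoxide can only eliminate towards C3 because C1 is now quaternary, so C2=C3 is placed without regiochemical choice and the diol stereocentres are untouched.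

Step 6
Reactants: 13 (1S,2S)-5,5-dimethoxy-1-(non-8-yn-1-yl)cyclohex-3-ene-1,2-diol; 14 oct-1-ene
Product: 17 (1S,2S)-1-[(8Z)-heptadec-8-en-1-yl]-5,5-dimethoxycyclohex-3-ene-1,2-diol, via B-octyl-9-BBN 15 (not isolated), via alkynylborate 16 (not isolated)
Conditions: 14 (slight excess over B–H), 9-BBN, 1,4-dioxane, rt → 60 °C (→ 15); then 13, (IPr)AgCl [IPr = 1,3-bis(2,6-diisopropylphenyl)imidazol-2-ylidene] (10 mol %), KOtBu (20 mol %), MeOH, 50 °C
Reagents that add atoms: none
Why: Anti-Markovnikov hydroboration of 14 puts boron on the future C10', and the monovalent silver alkoxide metalates the acidic C9'–H of 13 and hands the alkynyl group to the Lewis-acidic boron of 15, so both carbons to be joined sit on one boron atom in borate 16. The cationic silver (or a proton) then attacks C8' and the octyl group migrates from boron to C9' anti to that electrophile (1,2-metalate rearrangement), forming C9'–C10', after which stereoretentive protonolysis of the C8'–Ag and C9'–B bonds by MeOH leaves the two chains cis and expels the boron carrier as B-methoxy-9-BBN. The closest known reaction type is the silver–NHC-catalysed Z-selective hydroalkylation of terminal alkynes with B-alkyl-9-BBN reagents, a catalytic relative of the Zweifel olefination. No ring is closed and no stereocentre is created, and the only new stereo-element, the Z geometry of C8'=C9', is controlled by the anti relationship of migrating group and electrophile. Regioselectivity is secured because only the terminal carbon C9' can be bound to boron, and migration selectivity because the primary octyl group can align with the alkyne π system while the two bridgehead B–C bonds of the bicycle cannot. Chemoselectivity needs a medium free of B–H, which the excess of 14 secures, and the C1 ketal, the ring olefin C2=C3 and the free C4/C5 diol are inert to a trialkylborane, catalytic alkoxide and MeOH and are held seven methylenes away from the reacting terminus.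

Step 7
Reactants: 17 (1S,2S)-1-[(8Z)-heptadec-8-en-1-yl]-5,5-dimethoxycyclohex-3-ene-1,2-diol
Product: 18 (4S,5S)-5-[(8Z)-heptadec-8-en-1-yl]-4,5-dihydroxycyclohex-2-en-1-one (target)
Conditions: PPTS (cat.), acetone–H2O, 0 °C → rt
Reagents that add atoms: water O
Why: Acid-catalysed hydrolysis of an allylic dimethyl ketal, which ionises far more easily than anything else in the molecule, so a weak acid should release the C1 enone without dehydrating the tertiary C5 alcohol, ionising the allylic C4 alcohol or isomerising the Z olefin.

**Compound list**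
1 | trimethylsilylacetylene | C#C[Si](C)(C)C | starting material
2 | 1,6-dibromohexane | BrCCCCCCBr | starting material
3 | lithium (trimethylsilyl)acetylide | [Li]C#C[Si](C)(C)C | intermediate
4 | (8-bromooct-1-yn-1-yl)trimethylsilane | C[Si](C)(C)C#CCCCCCCBr | intermediate
5 | 3-methoxybenzyl alcohol | COc1cccc(CO)c1 | starting material
6 | (5-methoxycyclohexa-1,4-dien-1-yl)methanol | COC1=CCC=C(CO)C1 | intermediate
7 | [(1S,6S)-3-methoxy-7-oxabicyclo[4.1.0]hept-3-en-1-yl]methanol | COC1=CC[C@@H]2O[C@]2(CO)C1 | intermediate
8 | [8-(trimethylsilyl)oct-7-yn-1-yl]magnesium bromide | C[Si](C)(C)C#CCCCCCC[Mg]Br | intermediate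
9 | lithium (3R,4S)-7-methoxy-1-oxaspiro[2.5]oct-6-en-4-olate | COC1=CC[C@H]([O-])[C@]2(CO2)C1.[Li+] | intermediate
10 | (1S,2S)-5-methoxy-1-[9-(trimethylsilyl)non-8-yn-1-yl]cyclohex-4-ene-1,2-diol | C[Si](C)(C)C#CCCCCCCC[C@]1(O)CC(OC)=CC[C@@H]1O | intermediate
11 | (1S,2S)-5-methoxy-1-(non-8-yn-1-yl)cyclohex-4-ene-1,2-diol | C#CCCCCCCC[C@]1(O)CC(OC)=CC[C@@H]1O | intermediate
12 | (1S,2S)-5,5-dimethoxy-1-(non-8-yn-1-yl)-4-(phenylselanyl)cyclohexane-1,2-diol (configuration at the C–Se carbon not controlled and irrelevant) | C#CCCCCCCC[C@]1(O)CC(OC)(OC)C([Se]c2ccccc2)C[C@@H]1O | intermediate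
13 | (1S,2S)-5,5-dimethoxy-1-(non-8-yn-1-yl)cyclohex-3-ene-1,2-diol | C#CCCCCCCC[C@]1(O)CC(OC)(OC)C=C[C@@H]1O | intermediate
14 | oct-1-ene | C=CCCCCCC | starting material
15 | 9-octyl-9-borabicyclo[3.3.1]nonane (B-octyl-9-BBN) | CCCCCCCCB1C2CCCC1CCC2 | intermediate
16 | alkynyl(octyl)-9-borabicyclo[3.3.1]nonane borate anion, counter-ion (IPr)Ag+ | CCCCCCCC[B-]1(C#CCCCCCCC[C@]2(O)CC(OC)(OC)C=C[C@@H]2O)C3CCCC1CCC3 | intermediate
17 | (1S,2S)-1-[(8Z)-heptadec-8-en-1-yl]-5,5-dimethoxycyclohex-3-ene-1,2-diol | CCCCCCCC/C=C\CCCCCCC[C@]1(O)CC(OC)(OC)C=C[C@@H]1O | intermediate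
18 | (4S,5S)-5-[(8Z)-heptadec-8-en-1-yl]-4,5-dihydroxycyclohex-2-en-1-one | CCCCCCCC/C=C\CCCCCCC[C@]1(O)CC(=O)C=C[C@@H]1O | target

Total step count: 7. Longest linear sequence: 6 steps (5 → 6 → 7 → 11 → 13 → 17 → 18).

**Steps most likely to fail**

Step 4. The Payne equilibration may be slow or may lie too far on the side of the fused oxirane. The organocopper reagent would then open that oxirane at C4 or be consumed unproductively.
- The fallback separates rearrangement and C–C bond formation and sets out from 7.
- Aqueous NaOH in t-BuOH (Payne rearrangement with hydroxide capture at the CH2 terminus, enol ether stable to base) should give (1R,2S)-1-(hydroxymethyl)-5-methoxycyclohex-4-ene-1,2-diol F1.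
- Selective sulfonylation of the primary hydroxyl (TsCl, Et3N, Bu2SnO cat.) should give [(1R,2S)-1,2-dihydroxy-5-methoxycyclohex-4-en-1-yl]methyl 4-methylbenzenesulfonate F2.
- K2CO3 in MeOH should close it to the isolable (3R,4S)-7-methoxy-1-oxaspiro[2.5]oct-6-en-4-ol F3.
- F3 is opened with 8 and CuI, and the route is rejoined at 10.

Step 6. A cyclooctyl B–C bond may migrate in competition, the borane may be sequestered by the diol, protodeboronation may stay incomplete, or the Z geometry may erode.
- The fallback sets out from 13 and uses a stoichiometric, stereospecific sequence.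
- Hydroboration with pinacolborane (Cp2ZrHCl cat., excess reagent for the two hydroxyls, methanolic work-up) should give (1S,2S)-5,5-dimethoxy-1-[(8E)-9-(4,4,5,5-tetramethyl-1,3,2-dioxaborolan-2-yl)non-8-en-1-yl]cyclohex-3-ene-1,2-diol F4.
- n-Octyllithium (3 equiv), then I2, then NaOMe (Zweifel olefination: iodonium-triggered 1,2-shift of octyl and anti-elimination) should form the same C9'–C10' bond with inversion of olefin geometry. The route is rejoined at 17.

Step 5. The enol ether may be lost by acid-mediated methanolysis before selenenylation, the C1 oxocarbenium ion may be captured transannularly by the C4 hydroxyl, or the labile ketal may hydrolyse during the oxidation.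
- The fallback sets out from 11 and drops both selenium and the ketal.
- The silver-catalysed hydroalkylation with 15 is run on 11 itself (the methyl enol ether is base-stable). It should give (1S,2S)-1-[(8Z)-heptadec-8-en-1-yl]-5-methoxycyclohex-4-ene-1,2-diol F5.
- The enol ether is then dehydrogenated with divalent palladium (Pd(OAc)2, NaHCO3, wet MeCN, Saegusa–Ito type: palladation at C2, loss of the methyl group as MeOH, β-hydride elimination from C3). The route is rejoined directly at 18.

**Further compounds**
F1 | step 4 | (1R,2S)-1-(hydroxymethyl)-5-methoxycyclohex-4-ene-1,2-diol | OC[C@]1(O)CC(OC)=CC[C@@H]1O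
F2 | step 4 | [(1R,2S)-1,2-dihydroxy-5-methoxycyclohex-4-en-1-yl]methyl 4-methylbenzenesulfonate | Cc1ccc(cc1)S(=O)(=O)OC[C@]2(O)CC(OC)=CC[C@@H]2O
F3 | step 4 | (3R,4S)-7-methoxy-1-oxaspiro[2.5]oct-6-en-4-ol | COC1=CC[C@H](O)[C@]2(CO2)C1
F4 | step 6 | (1S,2S)-5,5-dimethoxy-1-[(8E)-9-(4,4,5,5-tetramethyl-1,3,2-dioxaborolan-2-yl)non-8-en-1-yl]cyclohex-3-ene-1,2-diol | CC1(C)OB(/C=C/CCCCCCC[C@]2(O)CC(OC)(OC)C=C[C@@H]2O)OC1(C)C
F5 | step 5 | (1S,2S)-1-[(8Z)-heptadec-8-en-1-yl]-5-methoxycyclohex-4-ene-1,2-diol | CCCCCCCC/C=C\CCCCCCC[C@]1(O)CC(OC)=CC[C@@H]1O
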